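**Retrosynthetic overview**

- Endgame: both silyl ethers come off last; the hydroxytiglate (acid 4) goes onto O6 after PMB removal; isopropyl arises from isopropenyl by RhCl(PPh3)3 hydrogenation; the angelate goes onto the C4 hydroxyl that the key step sets free.
- Key disconnection C5–C6: the cyclohexenone (the only ring, formed in this step) comes from acyclic epoxy enone 17, whose α′-enolate opens a cis-vinyl epoxide at its allylic carbon.
- Enabling feature: C5 lies between the O-bearing C4 and the O-bearing α-carbon C6 of the C1 ketone and carries a branched three-carbon group. C4–O/C5 can therefore be a cis-epoxide activated by isopropenyl, C6 a chelated Z enolate, and the C2=C3 alkene a rigid cis tether; epoxide geometry plus enolate geometry dictate the all-cis C4/C5/C6 array.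
- 17 comes from (Z)-iodoenal 11 (but-2-yne-1,4-diol, trans-hydroalumination–iodination, MnO2) by asymmetric γ-chloroallylboration/epoxide closure and Weinreb ketone synthesis with amide 6.

Key step: step 9

Remark: ring locants are C1 (ketone carbon), C2 (CH2OH-bearing), C3 (=CH), C4 (angelate), C5 (isopropyl), C6 (hydroxytiglate); the facial preference of the substituted chloroallylborane is assumed to follow that of the parent allyl-diisopinocampheylborane.

**Route**

Step 1
Reactants: 1 (tert-butyldimethylsilyloxy)acetaldehyde; 2 ethyl 2-(triphenyl-λ5-phosphanylidene)propanoate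
Product: 3 ethyl (2E)-4-{[tert-butyl(dimethyl)silyl]oxy}-2-methylbut-2-enoate
Conditions: CH2Cl2, rt
Reagents that add atoms: none
Why: Wittig olefination with a stabilised α-methyl ylide should give the E-trisubstituted enoate (ester trans to CH2OTBS), which is the tiglate geometry.

Step 2
Reactants: 3 ethyl (2E)-4-{[tert-butyl(dimethyl)silyl]oxy}-2-methylbut-2-enoate
Product: 4 (2E)-4-{[tert-butyl(dimethyl)silyl]oxy}-2-methylbut-2-enoic acid
Conditions: LiOH, THF/MeOH/H2O, 0 °C → rt; then 1 M HCl to pH 3, 0 °C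
Reagents that add atoms: lithium hydroxide, [Li+].[OH-]
Why: Ester saponification under mild conditions should leave the primary silyl ether and the E alkene untouched.

Step 3
Reactants: 5 2-chloro-N-methoxy-N-methylacetamide
Product: 6 N-methoxy-2-[(4-methoxyphenyl)methoxy]-N-methylacetamide
Conditions: 4-methoxybenzyl alcohol, NaH, THF, 0 °C → rt
Reagents that add atoms: 4-methoxybenzyl alcohol, COc1ccc(CO)cc1
Why: Williamson etherification, in which the alkoxide displaces the carbonyl-activated α-chloride while the N-methoxy-N-methylamide resists attack at its carbonyl carbon.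

Step 4
Reactants: 7 but-2-yne-1,4-diol
Product: 8 4-{[tert-butyl(dimethyl)silyl]oxy}but-2-yn-1-ol
Conditions: TBSCl (1 equiv), imidazole, THF, 0 °C → rt; 7 in threefold excess
Reagents that add atoms: tert-butyl(chloro)dimethylsilane, CC(C)(C)[Si](C)(C)Cl
Why: Statistical monosilylation of a symmetrical diol used in excess should give mainly the mono-ether.

Step 5
Reactants: 8 4-{[tert-butyl(dimethyl)silyl]oxy}but-2-yn-1-ol
Product: 10 (2Z)-4-{[tert-butyl(dimethyl)silyl]oxy}-3-iodobut-2-en-1-ol, via alkenylaluminate 9 (not isolated)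
Conditions: NaAlH2(OCH2CH2OCH3)2, THF, 0 °C; then I2, −78 °C → rt
Reagents that add atoms: iodine, II
Why: Hydroxyl-directed trans-hydroalumination of the propargylic alcohol places aluminium on the alkyne carbon remote from the free hydroxyl in a five-membered alkoxyaluminate, and iodinolysis with retention should give the Z iodoalkene (iodine cis to CH2OH).

Step 6
Reactants: 10 (2Z)-4-{[tert-butyl(dimethyl)silyl]oxy}-3-iodobut-2-en-1-ol
Product: 11 (2Z)-4-{[tert-butyl(dimethyl)silyl]oxy}-3-iodobut-2-enal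
Conditions: MnO2, CH2Cl2, rt, dark
Reagents that add atoms: none
Why: Allylic alcohol oxidation with MnO2 is neutral and should keep the Z geometry of the β-iodoenal.

Step 7
Reactants: 11 (2Z)-4-{[tert-butyl(dimethyl)silyl]oxy}-3-iodobut-2-enal; 12 3-chloro-2-methylprop-1-ene
Product: 15 tert-butyl({(2Z)-2-iodo-3-[(2S,3R)-3-(prop-1-en-2-yl)oxiran-2-yl]prop-2-en-1-yl}oxy)dimethylsilane, via chloroallylborane 13 (not isolated), via chlorohydrin 14 (not isolated)
Conditions: 12, LiN(c-C6H11)2, (+)-Ipc2BOMe, Et2O, −95 °C; BF3·OEt2; then 11, −95 → −78 °C; HOCH2CH2NH2, 0 °C; DBU, CH2Cl2, 0 °C → rt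
Reagents that add atoms: none
Why: Asymmetric γ-chloroallylboration through a chair-like six-membered transition state, in which the Z chloroallylborane should give the syn chlorohydrin and the isopinocampheyl groups of the (−)-α-pinene series should direct attack to the Re face of the aldehyde (4S,5S); base then closes the chlorohydrin with inversion at the chlorine-bearing carbon to the cis-vinyl epoxide.

Step 8
Reactants: 15 tert-butyl({(2Z)-2-iodo-3-[(2S,3R)-3-(prop-1-en-2-yl)oxiran-2-yl]prop-2-en-1-yl}oxy)dimethylsilane; 6 N-methoxy-2-[(4-methoxyphenyl)methoxy]-N-methylacetamide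
Product: 17 (3Z)-3-({[tert-butyl(dimethyl)silyl]oxy}methyl)-1-[(4-methoxyphenyl)methoxy]-4-[(2S,3R)-3-(prop-1-en-2-yl)oxiran-2-yl]but-3-en-2-one, via alkenyllithium 16 (not isolated)
Conditions: t-BuLi (2.1 equiv), Et2O, −78 °C; then 6, −78 → −40 °C; aq. NH4Cl
Reagents that add atoms: none
Why: Iodine–lithium exchange with retention of alkene geometry followed by Weinreb ketone synthesis, in which the chelated tetrahedral adduct prevents over-addition and the exchange at −78 °C should outrun attack on the epoxide.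

Step 9
Reactants: 17 (3Z)-3-({[tert-butyl(dimethyl)silyl]oxy}methyl)-1-[(4-methoxyphenyl)methoxy]-4-[(2S,3R)-3-(prop-1-en-2-yl)oxiran-2-yl]but-3-en-2-one
Product: 19 (4S,5S,6S)-2-({[tert-butyl(dimethyl)silyl]oxy}methyl)-4-hydroxy-6-[(4-methoxyphenyl)methoxy]-5-(prop-1-en-2-yl)cyclohex-2-en-1-one, via lithium enolate 18 (not isolated)
Conditions: LiN(SiMe3)2 (1.1 equiv), THF, −78 °C; then −78 → −10 °C; aq. NH4Cl
Reagents that add atoms: none
Why: The amide base removes a proton from the CH2 between the ketone and the PMB ether (the only kinetically accessible α-position of the enone) to give Z enolate 18, whose carbon attacks the isopropenyl-bearing, allylic oxirane carbon from the backside, forming C5–C6 and releasing the C4 alkoxide. The closest known reaction type is the intramolecular alkylation of a ketone enolate by an epoxide (epoxy-ketone cyclisation), steered to the distal oxirane carbon by vinyl activation. The carbocycle closes in the 6-(enolendo)-exo-tet mode with the leaving oxygen outside the new ring, whereas attack at the other oxirane carbon would be a geometrically disfavoured 5-(enolendo)-exo-tet closure. C5 is set by inversion of the (3R)-oxirane carbon, so the cis-epoxide becomes the 4,5-cis relationship, and C4 is carried through unchanged from step 7. C6 is set by enolate geometry: anti-periplanar displacement forces the departing oxygen equatorial and the isopropenyl group axial on the closing ring, while the Z enolate (O–PMB syn to O–Li through lithium chelation and avoidance of the C2 substituent) places the PMB-oxy group equatorial, that is cis to isopropenyl and to the C4 hydroxyl. The step needs C- over O-alkylation and six- over five-ring closure, which the lithium counter-ion in THF, the allylic activation of the attacked carbon and the low temperature (which also suppresses Cope rearrangement of the cis-dialkenyl oxirane) should secure.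

Step 10
Reactants: 19 (4S,5S,6S)-2-({[tert-butyl(dimethyl)silyl]oxy}methyl)-4-hydroxy-6-[(4-methoxyphenyl)methoxy]-5-(prop-1-en-2-yl)cyclohex-2-en-1-one; 20 (2Z)-2-methylbut-2-enoic acid (angelic acid)
Product: 22 (1S,5S,6S)-3-({[tert-butyl(dimethyl)silyl]oxy}methyl)-5-[(4-methoxyphenyl)methoxy]-4-oxo-6-(prop-1-en-2-yl)cyclohex-2-en-1-yl (2Z)-2-methylbut-2-enoate, via mixed anhydride 21 (not isolated)
Conditions: 20, 2,4,6-Cl3C6H2COCl, Et3N, toluene, rt; then 19, 60 °C
Reagents that add atoms: none
Why: Yamaguchi-type esterification through the mixed anhydride without a nucleophilic catalyst, conditions chosen because they should transfer the angeloyl group without Z to E isomerisation; acylation also masks the γ-hydroxy enone before the rhodium step.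

Step 11
Reactants: 22 (1S,5S,6S)-3-({[tert-butyl(dimethyl)silyl]oxy}methyl)-5-[(4-methoxyphenyl)methoxy]-4-oxo-6-(prop-1-en-2-yl)cyclohex-2-en-1-yl (2Z)-2-methylbut-2-enoate
Product: 23 (1S,5S,6S)-3-({[tert-butyl(dimethyl)silyl]oxy}methyl)-5-[(4-methoxyphenyl)methoxy]-4-oxo-6-(propan-2-yl)cyclohex-2-en-1-yl (2Z)-2-methylbut-2-enoate
Conditions: H2 (1 atm), RhCl(PPh3)3 (cat.), benzene, rt
Reagents that add atoms: none
Why: Homogeneous hydrogenation with RhCl(PPh3)3 should reduce the 1,1-disubstituted isopropenyl alkene far faster than the trisubstituted enone and angelate alkenes (the carvone to carvotanacetone selectivity); no stereocenter is formed.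

Step 12
Reactants: 23 (1S,5S,6S)-3-({[tert-butyl(dimethyl)silyl]oxy}methyl)-5-[(4-methoxyphenyl)methoxy]-4-oxo-6-(propan-2-yl)cyclohex-2-en-1-yl (2Z)-2-methylbut-2-enoate
Product: 24 (1S,5S,6R)-3-({[tert-butyl(dimethyl)silyl]oxy}methyl)-5-hydroxy-4-oxo-6-(propan-2-yl)cyclohex-2-en-1-yl (2Z)-2-methylbut-2-enoate
Conditions: DDQ, CH2Cl2/pH 7 buffer, 0 °C → rt
Reagents that add atoms: none
Why: Oxidative PMB ether cleavage by DDQ via the benzylic oxocarbenium ion should leave esters, enone and silyl ether untouched (the descriptor change at the isopropyl carbon is only a priority change).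

Step 13
Reactants: 24 (1S,5S,6R)-3-({[tert-butyl(dimethyl)silyl]oxy}methyl)-5-hydroxy-4-oxo-6-(propan-2-yl)cyclohex-2-en-1-yl (2Z)-2-methylbut-2-enoate; 4 (2E)-4-{[tert-butyl(dimethyl)silyl]oxy}-2-methylbut-2-enoic acid
Product: 25 (1S,5S,6S)-3-({[tert-butyl(dimethyl)silyl]oxy}methyl)-5-{[(2E)-4-{[tert-butyl(dimethyl)silyl]oxy}-2-methylbut-2-enoyl]oxy}-4-oxo-6-(propan-2-yl)cyclohex-2-en-1-yl (2Z)-2-methylbut-2-enoate
Conditions: 4, EDC·HCl, DMAP (cat.), CH2Cl2, 0 °C → rt
Reagents that add atoms: none
Why: Steglich-type carbodiimide esterification of the α-ketol hydroxyl at low temperature should avoid enolisation at C6 and 1,3-acyl migration of the angelate.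

Step 14
Reactants: 25 (1S,5S,6S)-3-({[tert-butyl(dimethyl)silyl]oxy}methyl)-5-{[(2E)-4-{[tert-butyl(dimethyl)silyl]oxy}-2-methylbut-2-enoyl]oxy}-4-oxo-6-(propan-2-yl)cyclohex-2-en-1-yl (2Z)-2-methylbut-2-enoate
Product: 26 (1S,5S,6S)-5-{[(2E)-4-hydroxy-2-methylbut-2-enoyl]oxy}-3-(hydroxymethyl)-4-oxo-6-(propan-2-yl)cyclohex-2-en-1-yl (2Z)-2-methylbut-2-enoate
Conditions: HF·pyridine, pyridine, THF, 0 °C → rt
Reagents that add atoms: none
Why: Fluoride-mediated desilylation of both primary silyl ethers under buffered, weakly acidic conditions should not trigger acyl migration or angelate isomerisation.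

**Compound list**

1 | (tert-butyldimethylsilyloxy)acetaldehyde | O=CCO[Si](C)(C)C(C)(C)C | starting material
2 | ethyl 2-(triphenyl-λ5-phosphanylidene)propanoate | CCOC(=O)C(C)=P(c1ccccc1)(c1ccccc1)c1ccccc1 | starting material
3 | ethyl (2E)-4-{[tert-butyl(dimethyl)silyl]oxy}-2-methylbut-2-enoate | CCOC(=O)/C(C)=C/CO[Si](C)(C)C(C)(C)C | intermediate
4 | (2E)-4-{[tert-butyl(dimethyl)silyl]oxy}-2-methylbut-2-enoic acid | OC(=O)/C(C)=C/CO[Si](C)(C)C(C)(C)C | intermediate
5 | 2-chloro-N-methoxy-N-methylacetamide | CON(C)C(=O)CCl | starting material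
6 | N-methoxy-2-[(4-methoxyphenyl)methoxy]-N-methylacetamide | CON(C)C(=O)COCc1ccc(OC)cc1 | intermediate
7 | but-2-yne-1,4-diol | OCC#CCO | starting material
8 | 4-{[tert-butyl(dimethyl)silyl]oxy}but-2-yn-1-ol | OCC#CCO[Si](C)(C)C(C)(C)C | intermediate
9 | sodium cyclic alkoxy(alkenyl)aluminate from 8 (five-membered O–CH2–CH=C–Al ring, two 2-methoxyethoxy groups on Al, CH2OTBS on the Al-bearing carbon) | [Na+].COCCO[Al-]1(OCCOC)OCC=C1CO[Si](C)(C)C(C)(C)C | intermediate (not isolated)
10 | (2Z)-4-{[tert-butyl(dimethyl)silyl]oxy}-3-iodobut-2-en-1-ol | OC/C=C(\I)CO[Si](C)(C)C(C)(C)C | intermediate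
11 | (2Z)-4-{[tert-butyl(dimethyl)silyl]oxy}-3-iodobut-2-enal | O=C/C=C(\I)CO[Si](C)(C)C(C)(C)C | intermediate
12 | 3-chloro-2-methylprop-1-ene | CC(=C)CCl | starting material
13 | [(2Z)-3-chloro-2-methylprop-2-en-1-yl]bis(isopinocampheyl)borane, isopinocampheyl groups of the (−)-α-pinene series | Cl/C=C(C)\CB([C@H]1C[C@H]2C[C@@H]([C@@H]1C)C2(C)C)[C@H]1C[C@H]2C[C@@H]([C@@H]1C)C2(C)C | intermediate (not isolated)
14 | (2Z,4S,5S)-1-{[tert-butyl(dimethyl)silyl]oxy}-5-chloro-2-iodo-6-methylhepta-2,6-dien-4-ol | I/C(CO[Si](C)(C)C(C)(C)C)=C\[C@H](O)[C@@H](Cl)C(C)=C | intermediate (not isolated)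
15 | tert-butyl({(2Z)-2-iodo-3-[(2S,3R)-3-(prop-1-en-2-yl)oxiran-2-yl]prop-2-en-1-yl}oxy)dimethylsilane | I/C(CO[Si](C)(C)C(C)(C)C)=C\[C@@H]1O[C@@H]1C(C)=C | intermediate
16 | alkenyllithium from 15 (lithium in place of iodine, cis to the (2S,3R)-oxiranyl group) | [Li]/C(CO[Si](C)(C)C(C)(C)C)=C\[C@@H]1O[C@@H]1C(C)=C | intermediate (not isolated)
17 | (3Z)-3-({[tert-butyl(dimethyl)silyl]oxy}methyl)-1-[(4-methoxyphenyl)methoxy]-4-[(2S,3R)-3-(prop-1-en-2-yl)oxiran-2-yl]but-3-en-2-one | COc1ccc(COCC(=O)/C(CO[Si](C)(C)C(C)(C)C)=C\[C@@H]2O[C@@H]2C(C)=C)cc1 | intermediate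
18 | lithium Z enolate of 17 (O–Li and O–PMB cis on the enolate C=C; enone C=C and (2S,3R)-oxirane unchanged) | COc1ccc(CO/C=C(\O[Li])/C(CO[Si](C)(C)C(C)(C)C)=C\[C@@H]2O[C@@H]2C(C)=C)cc1 | intermediate (not isolated)
19 | (4S,5S,6S)-2-({[tert-butyl(dimethyl)silyl]oxy}methyl)-4-hydroxy-6-[(4-methoxyphenyl)methoxy]-5-(prop-1-en-2-yl)cyclohex-2-en-1-one | O[C@H]1C=C(CO[Si](C)(C)C(C)(C)C)C(=O)[C@@H](OCc2ccc(OC)cc2)[C@H]1C(C)=C | intermediate
20 | (2Z)-2-methylbut-2-enoic acid (angelic acid) | C/C=C(/C)C(=O)O | starting material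
21 | (2Z)-2-methylbut-2-enoic 2,4,6-trichlorobenzoic anhydride | C/C=C(/C)C(=O)OC(=O)c1c(Cl)cc(Cl)cc1Cl | intermediate (not isolated)
22 | (1S,5S,6S)-3-({[tert-butyl(dimethyl)silyl]oxy}methyl)-5-[(4-methoxyphenyl)methoxy]-4-oxo-6-(prop-1-en-2-yl)cyclohex-2-en-1-yl (2Z)-2-methylbut-2-enoate | C/C=C(/C)C(=O)O[C@H]1C=C(CO[Si](C)(C)C(C)(C)C)C(=O)[C@@H](OCc2ccc(OC)cc2)[C@H]1C(C)=C | intermediate
23 | (1S,5S,6S)-3-({[tert-butyl(dimethyl)silyl]oxy}methyl)-5-[(4-methoxyphenyl)methoxy]-4-oxo-6-(propan-2-yl)cyclohex-2-en-1-yl (2Z)-2-methylbut-2-enoate | C/C=C(/C)C(=O)O[C@H]1C=C(CO[Si](C)(C)C(C)(C)C)C(=O)[C@@H](OCc2ccc(OC)cc2)[C@H]1C(C)C | intermediate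
24 | (1S,5S,6R)-3-({[tert-butyl(dimethyl)silyl]oxy}methyl)-5-hydroxy-4-oxo-6-(propan-2-yl)cyclohex-2-en-1-yl (2Z)-2-methylbut-2-enoate | C/C=C(/C)C(=O)O[C@H]1C=C(CO[Si](C)(C)C(C)(C)C)C(=O)[C@@H](O)[C@H]1C(C)C | intermediate
25 | (1S,5S,6S)-3-({[tert-butyl(dimethyl)silyl]oxy}methyl)-5-{[(2E)-4-{[tert-butyl(dimethyl)silyl]oxy}-2-methylbut-2-enoyl]oxy}-4-oxo-6-(propan-2-yl)cyclohex-2-en-1-yl (2Z)-2-methylbut-2-enoate | C/C=C(/C)C(=O)O[C@H]1C=C(CO[Si](C)(C)C(C)(C)C)C(=O)[C@@H](OC(=O)/C(C)=C/CO[Si](C)(C)C(C)(C)C)[C@H]1C(C)C | intermediate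
26 | (1S,5S,6S)-5-{[(2E)-4-hydroxy-2-methylbut-2-enoyl]oxy}-3-(hydroxymethyl)-4-oxo-6-(propan-2-yl)cyclohex-2-en-1-yl (2Z)-2-methylbut-2-enoate | C/C=C(/C)C(=O)O[C@H]1C=C(CO)C(=O)[C@@H](OC(=O)/C(C)=C/CO)[C@H]1C(C)C | target

**Summary and risks**

Total step count: 14. Longest linear sequence: 11 steps (steps 4 to 14).

Steps most likely to fail:

1. Step 9. The enolate oxygen may alkylate at the other oxirane carbon (five-membered enol ether that aromatises to a furan), the lithium enolate may open the epoxide too slowly, or the cis-dialkenyl oxirane may undergo Cope rearrangement on warming. The fallback is a Tsuji–Trost cyclisation, which needs the trans epoxide. It sets out from 11: epoxidation with the ylide of a (2-methylallyl)sulfonium salt of a chiral terpene-derived sulfide (KOH, MeCN/H2O) should give tert-butyl({(2Z)-2-iodo-3-[(2S,3S)-3-(prop-1-en-2-yl)oxiran-2-yl]prop-2-en-1-yl}oxy)dimethylsilane F1. Iodine–lithium exchange and acylation with 6 as in step 8 then give the trans epoxy enone (3Z)-3-({[tert-butyl(dimethyl)silyl]oxy}methyl)-1-[(4-methoxyphenyl)methoxy]-4-[(2S,3S)-3-(prop-1-en-2-yl)oxiran-2-yl]but-3-en-2-one F2. Pd(PPh3)4 (zerovalent palladium) in THF ionises the allylic C–O bond with inversion, the liberated alkoxide deprotonates the α′-position, and the enolate attacks the allyl face opposite the metal (net retention at C5). This comes back to the route at 19; if needed, C6 is corrected by enolisation with LiN(SiMe3)2 and kinetic protonation anti to isopropenyl.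

2. Step 7. At −95 °C the methyl-substituted chloroallylborane may form incompletely or unselectively (competing deprotonation of the methyl group, loss of Z geometry), eroding syn- and enantioselectivity. The fallback replaces reagent control by catalyst control with an isolable reagent. It sets out from 11: (Z)-2-(3-chloro-2-methylprop-2-en-1-yl)-4,4,5,5-tetramethyl-1,3,2-dioxaborolane, prepared and purified separately, is added under catalysis by a chiral BINOL-derived phosphoric acid (toluene, −30 °C) to give chlorohydrin 14. DBU closes 14 to the epoxide, which comes back to the route at 15.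

3. Step 10. The angeloyl group may isomerise Z to E during activation, or C6 may epimerise on prolonged warming with amine. The fallback builds the Z alkene on the substrate. It sets out from 19: DCC/DMAP esterification with 2-[bis(2,2,2-trifluoroethoxy)phosphoryl]propanoic acid gives (1S,5S,6S)-3-({[tert-butyl(dimethyl)silyl]oxy}methyl)-5-[(4-methoxyphenyl)methoxy]-4-oxo-6-(prop-1-en-2-yl)cyclohex-2-en-1-yl 2-[bis(2,2,2-trifluoroethoxy)phosphoryl]propanoate F3 (both epimers at the phosphonate carbon). Still–Gennari olefination (KN(SiMe3)2, 18-crown-6, THF, −78 °C; acetaldehyde) should give the Z-configured 2-methylbut-2-enoate, which comes back to the route at 22.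

Further compounds
F1 | step 9 | tert-butyl({(2Z)-2-iodo-3-[(2S,3S)-3-(prop-1-en-2-yl)oxiran-2-yl]prop-2-en-1-yl}oxy)dimethylsilane | I/C(CO[Si](C)(C)C(C)(C)C)=C\[C@@H]1O[C@H]1C(C)=C
F2 | step 9 | (3Z)-3-({[tert-butyl(dimethyl)silyl]oxy}methyl)-1-[(4-methoxyphenyl)methoxy]-4-[(2S,3S)-3-(prop-1-en-2-yl)oxiran-2-yl]but-3-en-2-one | COc1ccc(COCC(=O)/C(CO[Si](C)(C)C(C)(C)C)=C\[C@@H]2O[C@H]2C(C)=C)cc1
F0 | step 7 | none | none
F3 | step 10 | (1S,5S,6S)-3-({[tert-butyl(dimethyl)silyl]oxy}methyl)-5-[(4-methoxyphenyl)methoxy]-4-oxo-6-(prop-1-en-2-yl)cyclohex-2-en-1-yl 2-[bis(2,2,2-trifluoroethoxy)phosphoryl]propanoate | CC(C(=O)O[C@H]1C=C(CO[Si](C)(C)C(C)(C)C)C(=O)[C@@H](OCc2ccc(OC)cc2)[C@H]1C(C)=C)P(=O)(OCC(F)(F)F)OCC(F)(F)F
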